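**Strategy**

The tetrahydrofuran (O1, C2–C5) is traced back by Wolff ring contraction to a tetrahydropyran-4-one. This makes C5 and C4 of the furan, with their trans aryl/C9' pair, the β- and α-carbons of a 2-aryl-2,3-dihydropyran-4-one whose stereocentre becomes C2. In one operation an aryl cuprate adds to the enone and the enolate is alkylated with benzyl chloromethyl ether. This forms C5–aryl and C4–C9' and sets both centres from C2 (2,5-trans diaryl across O1, 4,5-trans). The precursor is the (S)-2-aryl-dihydropyranone from a catalytic asymmetric hetero-Diels–Alder reaction of O-benzylvanillin. The ketone carbon later leaves the ring as C9, and C3 is set by kinetic protonation.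

Key step: step 4

Assumption: (S)-BINOL is taken to deliver the 2S pyranone, by analogy with the facial preference of this titanium catalyst in aldehyde allylation; the sense would be checked on the first run (chiral HPLC, optical rotation) and (R)-BINOL used if it is opposite. Tetrahydrofuran numbering below: O1, C2 (aryl from the aldehyde), C3 (arm C9), C4 (arm C9'), C5 (aryl from the Grignard reagent).

**Route**

Step 1
Reactants: 1 4-(benzyloxy)-3-methoxybenzaldehyde (commercial O-benzylvanillin); 2 (E)-1-methoxy-3-(trimethylsilyloxy)buta-1,3-diene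
Product: 4 (2S)-2-(4-benzyloxy-3-methoxyphenyl)-2,3-dihydro-4H-pyran-4-one, via silylated aldol adduct 3 (not isolated)
Conditions: Ti(OiPr)4 (10 mol%), (S)-BINOL (20 mol%), 4 Å MS, Et2O, −20 °C; then CF3CO2H, CH2Cl2, 0 °C; recrystallisation if enantiomeric enrichment is needed
Reagents that add atoms: none
Why: Formal hetero-Diels–Alder reaction (Mukaiyama aldol addition, then acid-promoted oxa-Michael closure with loss of methanol), in which the chiral BINOL complex of tetravalent titanium differentiates the aldehyde faces and so sets C2.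

Step 2
Reactants: 5 4-bromo-2-methoxyphenol
Product: 6 1-(benzyloxy)-4-bromo-2-methoxybenzene
Conditions: BnBr, K2CO3, acetone, reflux
Reagents that add atoms: benzyl bromide, BrCc1ccccc1
Why: Williamson ether synthesis on the phenoxide, with no competing site.

Step 3
Reactants: 6 1-(benzyloxy)-4-bromo-2-methoxybenzene
Product: 7 (4-benzyloxy-3-methoxyphenyl)magnesium bromide (THF solution, titrated and used directly)
Conditions: Mg turnings, cat. I2, THF, 40–50 °C
Reagents that add atoms: magnesium, [Mg]
Why: Grignard formation by insertion of magnesium into the aryl C–Br bond; the aryl benzyl and methyl ethers are inert.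

Step 4
Reactants: 4 (2S)-2-(4-benzyloxy-3-methoxyphenyl)-2,3-dihydro-4H-pyran-4-one; 7 (4-benzyloxy-3-methoxyphenyl)magnesium bromide; 8 benzyl chloromethyl ether
Product: 11 (2S,3R,6S)-2,6-bis(4-benzyloxy-3-methoxyphenyl)-3-(benzyloxymethyl)tetrahydro-4H-pyran-4-one (2,6-trans, 2,3-trans), via diarylcuprate 9 (not isolated), via bromomagnesium enolate 10 (not isolated)
Conditions: 7 (2.4 equiv), CuBr·SMe2 (1.2 equiv), THF, −40 °C; 4, −78 → −40 °C; then DMPU, 8 (4 equiv, freshly distilled), −78 → −30 °C; aq NH4Cl/NH3
Reagents that add atoms: none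
Why: The magnesiocuprate 9 complexes the enone of 4, transfers one aryl group to the β-carbon C6 by oxidative addition and reductive elimination at copper, and leaves the regiodefined enolate 10, which is C-alkylated at C5 by the reactive chloromethyl ether in an SN2 displacement. This is the tandem conjugate addition–enolate alkylation (three-component coupling) of cyclic enones, and cuprates are known to add trans to the C2 substituent of 2-substituted 2,3-dihydro-4H-pyran-4-ones. No ring is closed. The new aryl-bearing centre (C2 of 11) is controlled by the existing stereocentre: with its aryl pseudo-equatorial in the half-chair, the stereoelectronically preferred axial attack at the β-carbon comes from the opposite face and gives the 2,6-trans relationship. The adjacent centre (C3 of 11) is controlled by the aryl group just installed, since the electrophile approaches the enolate face anti to it, and the resulting 2,3-trans ketone is also the more stable epimer. The step needs C- over O-alkylation and an enolate that does not open by β-elimination of the ring oxygen; low temperature, DMPU, excess electrophile and the poor overlap of the endocyclic C–O bond with the enolate π system should secure both.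

Step 5
Reactants: 11 (2S,3R,6S)-2,6-bis(4-benzyloxy-3-methoxyphenyl)-3-(benzyloxymethyl)tetrahydro-4H-pyran-4-one
Product: 14 (2S,3R,6R)-2,6-bis(4-benzyloxy-3-methoxyphenyl)-3-(benzyloxymethyl)-5-diazotetrahydro-4H-pyran-4-one, via lithium enolate 12 (not isolated), via trifluoroacetyl ketone 13 (not isolated)
Conditions: LiN(SiMe3)2, THF, −78 °C; CF3CO2CH2CF3, −78 °C; aq HCl; crude, then 4-AcNHC6H4SO2N3, Et3N, H2O (1 equiv), MeCN, rt
Reagents that add atoms: 4-acetamidobenzenesulfonyl azide, CC(=O)Nc1ccc(cc1)S(=O)(=O)N=[N+]=[N-] (the two diazo nitrogens); 2,2,2-trifluoroethyl trifluoroacetate, FC(F)(F)C(=O)OCC(F)(F)F (trifluoroacetyl group of intermediate 13 only, lost again)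
Why: Detrifluoroacetylative diazo transfer (Claisen-type acylation of the kinetic enolate at the unsubstituted C5 methylene, then Regitz-type transfer to the activated 1,3-dicarbonyl), run cold so that the enolate neither opens the ring nor touches C3; no stereocentre is made, and the C6 descriptor changes only through CIP priority.

Step 6
Reactants: 14 (2S,3R,6R)-2,6-bis(4-benzyloxy-3-methoxyphenyl)-3-(benzyloxymethyl)-5-diazotetrahydro-4H-pyran-4-one
Product: 17 methyl (2S,3R,4R,5S)-2,5-bis(4-benzyloxy-3-methoxyphenyl)-4-(benzyloxymethyl)tetrahydrofuran-3-carboxylate (2-aryl, 3-ester and 4-benzyloxymethyl mutually cis; 5-aryl trans), via ketene 15 (not isolated), via ester enol 16 (not isolated)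
Conditions: hν (365 nm, borosilicate glass), degassed MeOH–THF, −20 °C
Reagents that add atoms: methanol, CO
Why: Photochemical Wolff rearrangement: the ring-locked s-cis diazo ketone loses N2 with concerted 1,2-shift of the benzyloxymethyl-bearing carbon (retention) to give ketene 15, methanol adds to give enol 16, and 16 is protonated at the new C3 on the face opposite the flanking C2 aryl and C4 benzyloxymethyl groups, which places the ester cis to both (kinetic product; no base present).

Step 7
Reactants: 17 methyl (2S,3R,4R,5S)-2,5-bis(4-benzyloxy-3-methoxyphenyl)-4-(benzyloxymethyl)tetrahydrofuran-3-carboxylate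
Product: 18 [(2S,3S,4R,5S)-2,5-bis(4-benzyloxy-3-methoxyphenyl)-4-(benzyloxymethyl)tetrahydrofuran-3-yl]methanol
Conditions: LiAlH4, THF, −20 → 0 °C; H2O/aq NaOH work-up
Reagents that add atoms: none
Why: Hydride reduction of the ester to the primary alcohol, which is faster than α-deprotonation, so the kinetically set C3 centre should not epimerise; benzyl ethers are inert.

Step 8
Reactants: 18 [(2S,3S,4R,5S)-2,5-bis(4-benzyloxy-3-methoxyphenyl)-4-(benzyloxymethyl)tetrahydrofuran-3-yl]methanol
Product: 19 [(2S,3S,4R,5S)-2,5-bis(4-hydroxy-3-methoxyphenyl)tetrahydrofuran-3,4-diyl]dimethanol (target)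
Conditions: H2 (1 atm), 10% Pd/C, EtOAc–MeOH, rt, stopped at full conversion
Reagents that add atoms: none
Why: Catalytic hydrogenolysis removes the two aryl benzyl ethers and the primary alkyl benzyl ether under neutral conditions, under which the ring benzylic C–O bonds should cleave more slowly; no stereocentre is involved.

**Compound list**

1 | 4-(benzyloxy)-3-methoxybenzaldehyde | COc1cc(C=O)ccc1OCc1ccccc1 | starting material
2 | (E)-1-methoxy-3-(trimethylsilyloxy)buta-1,3-diene | CO/C=C/C(=C)O[Si](C)(C)C | starting material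
3 | (1E,5S)-5-(4-benzyloxy-3-methoxyphenyl)-1-methoxy-5-(trimethylsilyloxy)pent-1-en-3-one | CO/C=C/C(=O)C[C@H](O[Si](C)(C)C)c1ccc(OCc2ccccc2)c(OC)c1 | intermediate (not isolated)
4 | (2S)-2-(4-benzyloxy-3-methoxyphenyl)-2,3-dihydro-4H-pyran-4-one | COc1cc(ccc1OCc1ccccc1)[C@H]2OC=CC(=O)C2 | intermediate
5 | 4-bromo-2-methoxyphenol | COc1cc(Br)ccc1O | starting material
6 | 1-(benzyloxy)-4-bromo-2-methoxybenzene | COc1cc(Br)ccc1OCc1ccccc1 | intermediate
7 | (4-benzyloxy-3-methoxyphenyl)magnesium bromide | COc1cc([Mg]Br)ccc1OCc1ccccc1 | intermediate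
8 | benzyl chloromethyl ether | ClCOCc1ccccc1 | starting material
9 | bromomagnesium bis(4-benzyloxy-3-methoxyphenyl)cuprate | COc1cc([Cu-]c2ccc(OCc3ccccc3)c(OC)c2)ccc1OCc1ccccc1.[Mg+]Br | intermediate (not isolated)
10 | bromomagnesium (2S,6S)-2,6-bis(4-benzyloxy-3-methoxyphenyl)-3,6-dihydro-2H-pyran-4-olate (2,6-trans) | COc1cc(ccc1OCc1ccccc1)[C@H]2O[C@H](c3ccc(OCc4ccccc4)c(OC)c3)C=C(O[Mg]Br)C2 | intermediate (not isolated)
11 | (2S,3R,6S)-2,6-bis(4-benzyloxy-3-methoxyphenyl)-3-(benzyloxymethyl)tetrahydro-4H-pyran-4-one | COc1cc(ccc1OCc1ccccc1)[C@H]2O[C@H](c3ccc(OCc4ccccc4)c(OC)c3)[C@@H](COCc5ccccc5)C(=O)C2 | intermediate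
12 | kinetic lithium enolate of 11 (enolised toward the C5 methylene; C2, C3 and C6 unchanged) | COc1cc(ccc1OCc1ccccc1)[C@H]2O[C@H](c3ccc(OCc4ccccc4)c(OC)c3)[C@@H](COCc5ccccc5)C(O[Li])=C2 | intermediate (not isolated)
13 | 5-(trifluoroacetyl) derivative of 11 (C5 undefined, largely enolised) | COc1cc(ccc1OCc1ccccc1)[C@H]2O[C@H](c3ccc(OCc4ccccc4)c(OC)c3)[C@@H](COCc5ccccc5)C(=O)C2C(=O)C(F)(F)F | intermediate (not isolated)
14 | (2S,3R,6R)-2,6-bis(4-benzyloxy-3-methoxyphenyl)-3-(benzyloxymethyl)-5-diazotetrahydro-4H-pyran-4-one | COc1cc(ccc1OCc1ccccc1)[C@H]2O[C@H](c3ccc(OCc4ccccc4)c(OC)c3)[C@@H](COCc5ccccc5)C(=O)C2=[N+]=[N-] | intermediate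
15 | ring-contracted ketene, 2,5-bis(4-benzyloxy-3-methoxyphenyl)-4-(benzyloxymethyl)-3-(oxomethylidene)tetrahydrofuran (C2, C4, C5 as in 17) | COc1cc(ccc1OCc1ccccc1)[C@H]2O[C@H](c3ccc(OCc4ccccc4)c(OC)c3)[C@@H](COCc5ccccc5)C2=C=O | intermediate (not isolated)
16 | enol (methyl ketene hemiacetal) of ester 17 | COc1cc(ccc1OCc1ccccc1)[C@H]2O[C@H](c3ccc(OCc4ccccc4)c(OC)c3)[C@@H](COCc5ccccc5)C2=C(O)OC | intermediate (not isolated)
17 | methyl (2S,3R,4R,5S)-2,5-bis(4-benzyloxy-3-methoxyphenyl)-4-(benzyloxymethyl)tetrahydrofuran-3-carboxylate | COc1cc(ccc1OCc1ccccc1)[C@H]2O[C@H](c3ccc(OCc4ccccc4)c(OC)c3)[C@@H](COCc5ccccc5)[C@H]2C(=O)OC | intermediate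
18 | [(2S,3S,4R,5S)-2,5-bis(4-benzyloxy-3-methoxyphenyl)-4-(benzyloxymethyl)tetrahydrofuran-3-yl]methanol | COc1cc(ccc1OCc1ccccc1)[C@H]2O[C@H](c3ccc(OCc4ccccc4)c(OC)c3)[C@@H](COCc5ccccc5)[C@H]2CO | intermediate
19 | [(2S,3S,4R,5S)-2,5-bis(4-hydroxy-3-methoxyphenyl)tetrahydrofuran-3,4-diyl]dimethanol | COc1cc([C@H]2O[C@H](c3ccc(O)c(OC)c3)[C@@H](CO)[C@H]2CO)ccc1O | target

**Summary**

Total step count: 8.
Longest linear sequence: 7 steps (5 → 6 → 7 → 11 → 14 → 17 → 18 → 19; 6 steps from aldehyde 1).

**Steps most likely to fail**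

1. Step 4. The ambident magnesium enolate may be alkylated on oxygen by the hard chloromethyl ether. Alternatively, the alkylation may be slow enough that proton exchange or ring opening by β-elimination competes. The fallback makes the two bonds in separate operations. It sets out from 4 and 7: the cuprate addition is run in the presence of Me3SiCl to give the silyl enol ether (2S,6S)-2,6-bis(4-benzyloxy-3-methoxyphenyl)-4-(trimethylsilyloxy)-3,6-dihydro-2H-pyran F1. This is hydroxymethylated with aqueous formaldehyde and catalytic Yb(OTf)3 in THF (Mukaiyama aldol reaction, electrophile anti to the neighbouring aryl) to give (2S,3R,6S)-2,6-bis(4-benzyloxy-3-methoxyphenyl)-3-(hydroxymethyl)tetrahydro-4H-pyran-4-one F2. Benzylation under neutral conditions with 2-benzyloxy-1-methylpyridinium triflate and MgO in PhCF3 at about 85 °C brings the fallback back to the route at 11.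

2. Step 6. The ester enol may be protonated with insufficient facial bias, or the all-cis ester may epimerise at C3 to the more stable 2,3-trans isomer. The fallback resets C3 in a separate kinetic protonation. It sets out from 17 contaminated with its C3 epimer, methyl (2S,3S,4R,5S)-2,5-bis(4-benzyloxy-3-methoxyphenyl)-4-(benzyloxymethyl)tetrahydrofuran-3-carboxylate F4. LiN(iPr)2 in THF at −78 °C converts both epimers into the same lithium ester enolate of 17 F5; ring opening from this exocyclic enolate would be the disfavoured reverse of a 5-endo closure. F5 is quenched at −78 °C with the hindered proton donor 2,6-di-tert-butyl-4-methylphenol, which should approach opposite the C2 aryl and C4 benzyloxymethyl groups, and the fallback comes back to the route at 17.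

3. Step 5. Enolate formation may trigger β-elimination of the ring oxygen at the benzylic carbon, with reclosure to the 2,6-cis ketone, or deprotonation at the substituted α-carbon with loss of benzyloxide. The fallback avoids the metal enolate. It sets out from 11: condensation with tert-butoxybis(dimethylamino)methane in toluene at 60–80 °C at the unhindered methylene gives the enaminone (E)-5-(dimethylaminomethylene) derivative of 11 F3. Diazo transfer to F3 with p-toluenesulfonyl azide in MeCN at rt, with loss of the N-sulfonylformamidine, brings the fallback back to the route at 14.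

**Further compounds**

F1 | step 4 | (2S,6S)-2,6-bis(4-benzyloxy-3-methoxyphenyl)-4-(trimethylsilyloxy)-3,6-dihydro-2H-pyran | COc1cc(ccc1OCc1ccccc1)[C@H]2O[C@H](c3ccc(OCc4ccccc4)c(OC)c3)C=C(O[Si](C)(C)C)C2
F2 | step 4 | (2S,3R,6S)-2,6-bis(4-benzyloxy-3-methoxyphenyl)-3-(hydroxymethyl)tetrahydro-4H-pyran-4-one | COc1cc(ccc1OCc1ccccc1)[C@H]2O[C@H](c3ccc(OCc4ccccc4)c(OC)c3)[C@@H](CO)C(=O)C2
F3 | step 5 | (E)-5-(dimethylaminomethylene) derivative of 11 (stereocentres as in 11) | COc1cc(ccc1OCc1ccccc1)[C@H]2O[C@H](c3ccc(OCc4ccccc4)c(OC)c3)[C@@H](COCc5ccccc5)C(=O)/C2=C/N(C)C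
F4 | step 6 | methyl (2S,3S,4R,5S)-2,5-bis(4-benzyloxy-3-methoxyphenyl)-4-(benzyloxymethyl)tetrahydrofuran-3-carboxylate (C3 epimer of 17) | COc1cc(ccc1OCc1ccccc1)[C@H]2O[C@H](c3ccc(OCc4ccccc4)c(OC)c3)[C@@H](COCc5ccccc5)[C@@H]2C(=O)OC
F5 | step 6 | lithium ester enolate of 17 | COc1cc(ccc1OCc1ccccc1)[C@H]2O[C@H](c3ccc(OCc4ccccc4)c(OC)c3)[C@@H](COCc5ccccc5)C2=C(OC)O[Li]
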